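**Retrosynthetic overview**

1. Target 23 comes from Teuber oxidation of resorcinol 22, which is the deprotected form of (S)-allylic alcohol 21, made by CBS reduction of E-enone 19.
2. Enone 19 comes from cross-metathesis of isopropenyl ketone 13 with allyl arene 18 (from orcinol by chlorination, MOM protection and ortho-lithiation/allylation).
3. Key disconnection: the ketone carbon–alkenyl carbon bond of 13, made from keto aldehyde 11 used as an acyl anion equivalent (acyl radical/acyl nickel from its C–H bond) and 2-bromopropene 12.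
4. Aldehyde 11 comes from vinyl ketone 10 (anti-Markovnikov Wacker), made from (R)-3,4-dimethylcyclohexenone 8 by vinyl conjugate addition/enolate methylation; 8 comes from (R)-4-methylcyclohexenone 5.
5. Ring order: the cyclohexanone is the only ring built (Michael addition then aldol closure, steps 1–2); the quinone ring is bought as orcinol and oxidised last.

Assumption: the target is taken exactly as the SMILES gives it, (2E,4S) in the chain and (1S,2S,6R) in the ring, i.e. the methyl alpha to the ring ketone is cis to the side chain and trans to the other two ring methyls.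

**Route**

Step 1
Reactants: 1 propanal; 2 but-3-en-2-one (methyl vinyl ketone)
Product: 3 (2R)-2-methyl-5-oxohexanal
Conditions: (S)-2-[methoxy(diphenyl)methyl]pyrrolidine (5 mol %), ethyl 3,4-dihydroxybenzoate (20 mol %), neat, 4 °C
Reagents that add atoms: none
Why: Enamine-catalysed asymmetric Michael addition, in which the anti (E)-enamine of propanal is shielded on one face by the CPh2OMe group so the enone adds to the open face and sets the alpha carbon as (R), the same facial sense that gives (2R) adducts with nitroalkenes.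

Step 2
Reactants: 3 (2R)-2-methyl-5-oxohexanal
Product: 5 (4R)-4-methylcyclohex-2-en-1-one, via aldol adduct 4 (not isolated)
Conditions: KOH (aq.), n-Bu4NOH (cat.), Et2O/THF, 40 °C
Reagents that add atoms: none
Why: Intramolecular aldol condensation (Robinson-type closure) of the methyl ketone enolate onto the aldehyde followed by E1cB dehydration forms the six-membered ring, and the existing stereocentre becomes C4 without being touched if the reaction time is kept short.

Step 3
Reactants: 5 (4R)-4-methylcyclohex-2-en-1-one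
Product: 8 (4R)-3,4-dimethylcyclohex-2-en-1-one, via bromomagnesium enolate 6 (not isolated), via sulfilimine adduct 7 (not isolated)
Conditions: MeMgBr, CuBr·SMe2 (5 mol %), THF, −40 °C; then PhS(Cl)=N-t-Bu, −78 °C → rt
Reagents that add atoms: methylmagnesium bromide, C[Mg]Br
Why: CuBr·SMe2-catalysed (Kharasch) conjugate addition of MeMgBr gives the enolate regiospecifically, and Mukaiyama dehydrogenation (S-attack on the sulfinimidoyl chloride, then syn-elimination of the sulfenamide) restores the C2=C3 alkene, so the net result is beta-methylation with C4 (R) retained.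

Step 4
Reactants: 8 (4R)-3,4-dimethylcyclohex-2-en-1-one
Product: 10 (2S,3S,4R)-3-ethenyl-2,3,4-trimethylcyclohexan-1-one, via bromomagnesium enolate 9 (not isolated)
Conditions: CH2=CHMgBr, CuBr·SMe2 (20 mol %), THF, −78 → −20 °C; then MeI, DMPU, −20 °C → rt
Reagents that add atoms: vinylmagnesium bromide, C=C[Mg]Br; iodomethane, CI
Why: CuBr·SMe2-catalysed conjugate addition delivers vinyl axially anti to the C4 methyl (quaternary C3, S), and enolate alkylation of the regiospecific enolate then occurs anti to the axial C3 methyl in the half-chair that keeps the C4 methyl equatorial, placing the new C2 methyl cis to vinyl (2S), because the opposite approach meets a syn-axial clash with the C4 methyl.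

Step 5
Reactants: 10 (2S,3S,4R)-3-ethenyl-2,3,4-trimethylcyclohexan-1-one
Product: 11 2-[(1S,2S,6R)-1,2,6-trimethyl-3-oxocyclohexyl]acetaldehyde
Conditions: PdCl2(PhCN)2 (10 mol %), CuCl2·2H2O (10 mol %), AgNO2 (5 mol %), O2 (1 atm), t-BuOH/MeNO2 (15:1), rt
Reagents that add atoms: dioxygen, O=O
Why: Nitrite-modified Tsuji–Wacker oxidation is aldehyde-selective, and the fully substituted allylic carbon further disfavours Markovnikov attack, so the vinyl group becomes CH2–CHO without touching the ketone or any stereocentre.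

Step 6
Reactants: 11 2-[(1S,2S,6R)-1,2,6-trimethyl-3-oxocyclohexyl]acetaldehyde; 12 2-bromopropene
Product: 13 (2S,3S,4R)-2,3,4-trimethyl-3-(3-methyl-2-oxobut-3-en-1-yl)cyclohexan-1-one
Conditions: 12 (3 equiv), Ir[dF(CF3)ppy]2(dtbbpy)PF6 (1 mol %), NiBr2·dme (10 mol %), dtbbpy (10 mol %), quinuclidine (10 mol %), K2CO3 (1.5 equiv), 1,4-dioxane, blue LEDs, rt
Reagents that add atoms: none
Why: Proposed new method: the quinuclidinium radical cation generated by excited Ir[dF(CF3)ppy]2(dtbbpy)PF6 abstracts the hydridic formyl hydrogen of 11 to give a nucleophilic acyl radical (an acyl anion equivalent), zerovalent nickel inserts into the C–Br bond of 12 to give (dtbbpy)Ni(Br)(C(CH3)=CH2), this captures the acyl radical and the resulting trivalent nickel acyl alkenyl species reductively eliminates the enone, so two normally electrophilic carbons (the CHO carbon and the C–Br carbon) are joined with no new stereocentre; the closest known reaction type is the nickel/photoredox/hydrogen-atom-transfer C–H arylation of aldehydes with aryl bromides.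

Step 7
Reactants: 14 5-methylbenzene-1,3-diol (orcinol)
Product: 15 4-chloro-5-methylbenzene-1,3-diol
Conditions: SO2Cl2 (1.0 equiv), Et2O, 0 °C → rt
Reagents that add atoms: sulfuryl chloride, ClS(Cl)(=O)=O
Why: Electrophilic aromatic chlorination of the doubly activated ring occurs at C4 (para to one hydroxyl, ortho to the other), the usual site of substitution in orcinol, and one equivalent limits dichlorination.

Step 8
Reactants: 15 4-chloro-5-methylbenzene-1,3-diol
Product: 16 1-chloro-2,4-bis(methoxymethoxy)-6-methylbenzene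
Conditions: MOMCl (2.5 equiv), i-Pr2NEt, CH2Cl2, 0 °C → rt
Reagents that add atoms: chloromethyl methyl ether, COCCl
Why: Williamson-type O-alkylation of both phenols gives MOM ethers that direct the following lithiation and survive metathesis and borane reduction.

Step 9
Reactants: 16 1-chloro-2,4-bis(methoxymethoxy)-6-methylbenzene
Product: 18 1-chloro-2,4-bis(methoxymethoxy)-6-methyl-3-(prop-2-en-1-yl)benzene, via aryllithium 17 (not isolated)
Conditions: n-BuLi, THF, 0 °C; then CuBr·SMe2 (10 mol %), allyl bromide, −78 °C → rt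
Reagents that add atoms: allyl bromide, C=CCBr
Why: Directed ortho-metalation takes place at the carbon flanked by both MOM ethers, and CuBr·SMe2-catalysed SN2 allylation of the aryllithium installs the allyl group there.

Step 10
Reactants: 13 (2S,3S,4R)-2,3,4-trimethyl-3-(3-methyl-2-oxobut-3-en-1-yl)cyclohexan-1-one; 18 1-chloro-2,4-bis(methoxymethoxy)-6-methyl-3-(prop-2-en-1-yl)benzene
Product: 19 (2S,3S,4R)-3-{(3E)-5-[3-chloro-2,6-bis(methoxymethoxy)-4-methylphenyl]-3-methyl-2-oxopent-3-en-1-yl}-2,3,4-trimethylcyclohexan-1-one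
Conditions: second-generation Hoveyda–Grubbs catalyst RuCl2(H2IMes)(=CH-C6H4-2-O-i-Pr) (7.5 mol %), 18 (2 equiv), CH2Cl2, 40 °C
Reagents that add atoms: none
Why: Olefin cross-metathesis between the terminal allyl arene and the 1,1-disubstituted enone releases ethene and gives the trisubstituted enone as the thermodynamically preferred E isomer (side-chain CH2 trans to the carbonyl), which fixes the E-alkene of the target.

Step 11
Reactants: 19 (2S,3S,4R)-3-{(3E)-5-[3-chloro-2,6-bis(methoxymethoxy)-4-methylphenyl]-3-methyl-2-oxopent-3-en-1-yl}-2,3,4-trimethylcyclohexan-1-one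
Product: 21 (2S,3S,4R)-3-{(2S,3E)-5-[3-chloro-2,6-bis(methoxymethoxy)-4-methylphenyl]-2-hydroxy-3-methylpent-3-en-1-yl}-2,3,4-trimethylcyclohexan-1-one, via catechol borate ester 20 (not isolated)
Conditions: (R)-2-methyl-CBS-oxazaborolidine (0.5 equiv), catecholborane (1.3 equiv), toluene, −78 °C; then MeOH, pH 7 buffer
Reagents that add atoms: none
Why: Corey–Bakshi–Shibata reduction, in which the oxazaborolidine binds the more Lewis-basic and less hindered enone carbonyl anti to the alkenyl (large) group and the (R)-catalyst delivers hydride to the face that gives the (S)-allylic alcohol, while the flanked ring ketone reacts more slowly at −78 °C.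

Step 12
Reactants: 21 (2S,3S,4R)-3-{(2S,3E)-5-[3-chloro-2,6-bis(methoxymethoxy)-4-methylphenyl]-2-hydroxy-3-methylpent-3-en-1-yl}-2,3,4-trimethylcyclohexan-1-one
Product: 22 (2S,3S,4R)-3-[(2S,3E)-5-(3-chloro-2,6-dihydroxy-4-methylphenyl)-2-hydroxy-3-methylpent-3-en-1-yl]-2,3,4-trimethylcyclohexan-1-one
Conditions: HCl (0.5 M) in MeOH, 25 °C
Reagents that add atoms: none
Why: Acid-catalysed acetal cleavage (MOM deprotection) by methanolysis frees both phenols under conditions mild enough for the allylic alcohol and for the stereocentre alpha to the ketone.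

Step 13
Reactants: 22 (2S,3S,4R)-3-[(2S,3E)-5-(3-chloro-2,6-dihydroxy-4-methylphenyl)-2-hydroxy-3-methylpent-3-en-1-yl]-2,3,4-trimethylcyclohexan-1-one
Product: 23 2-chloro-5-hydroxy-3-methyl-6-{(2E,4S)-4-hydroxy-3-methyl-5-[(1S,2S,6R)-1,2,6-trimethyl-3-oxocyclohexyl]pent-2-en-1-yl}cyclohexa-2,5-diene-1,4-dione
Conditions: (KSO3)2NO (2.5 equiv), KH2PO4 (aq.), acetone/H2O, 0 °C → rt
Reagents that add atoms: potassium nitrosodisulfonate, [K+].[K+].[O]N(S(=O)(=O)[O-])S(=O)(=O)[O-]
Why: Teuber oxidation, in which (KSO3)2NO oxidises the resorcinol at its only unsubstituted ring carbon (para to one hydroxyl) to the para-quinone and leaves the other hydroxyl as the hydroxyquinone OH, under buffered neutral conditions that spare the ketone, the allylic alcohol and the alkene.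

**Compound list**

1 | propanal | CCC=O | starting material
2 | but-3-en-2-one (methyl vinyl ketone) | CC(=O)C=C | starting material
3 | (2R)-2-methyl-5-oxohexanal | O=C[C@H](C)CCC(C)=O | intermediate
4 | (4R)-3-hydroxy-4-methylcyclohexan-1-one (aldol adduct, C3 epimers) | O=C1CC(O)[C@H](C)CC1 | intermediate
5 | (4R)-4-methylcyclohex-2-en-1-one | O=C1C=C[C@H](C)CC1 | intermediate
6 | bromomagnesium (3S,4R)-3,4-dimethylcyclohex-1-en-1-olate | Br[Mg]OC1=C[C@@H](C)[C@H](C)CC1 | intermediate
7 | (3S,4R)-2-(N-tert-butyl-S-phenylsulfinimidoyl)-3,4-dimethylcyclohexan-1-one (C2 epimers) | O=C1C(S(=NC(C)(C)C)c2ccccc2)[C@@H](C)[C@H](C)CC1 | intermediate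
8 | (4R)-3,4-dimethylcyclohex-2-en-1-one | O=C1C=C(C)[C@H](C)CC1 | intermediate
9 | bromomagnesium (3S,4R)-3-ethenyl-3,4-dimethylcyclohex-1-en-1-olate | C=C[C@@]1(C)[C@H](C)CCC(O[Mg]Br)=C1 | intermediate
10 | (2S,3S,4R)-3-ethenyl-2,3,4-trimethylcyclohexan-1-one | C=C[C@@]1(C)[C@H](C)CCC(=O)[C@H]1C | intermediate
11 | 2-[(1S,2S,6R)-1,2,6-trimethyl-3-oxocyclohexyl]acetaldehyde | O=CC[C@@]1(C)[C@H](C)CCC(=O)[C@H]1C | intermediate
12 | 2-bromopropene | CC(Br)=C | starting material
13 | (2S,3S,4R)-2,3,4-trimethyl-3-(3-methyl-2-oxobut-3-en-1-yl)cyclohexan-1-one | C=C(C)C(=O)C[C@@]1(C)[C@H](C)CCC(=O)[C@H]1C | intermediate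
14 | 5-methylbenzene-1,3-diol (orcinol) | Cc1cc(O)cc(O)c1 | starting material
15 | 4-chloro-5-methylbenzene-1,3-diol | Cc1cc(O)cc(O)c1Cl | intermediate
16 | 1-chloro-2,4-bis(methoxymethoxy)-6-methylbenzene | Cc1cc(OCOC)cc(OCOC)c1Cl | intermediate
17 | [3-chloro-2,6-bis(methoxymethoxy)-4-methylphenyl]lithium | Cc1cc(OCOC)c([Li])c(OCOC)c1Cl | intermediate
18 | 1-chloro-2,4-bis(methoxymethoxy)-6-methyl-3-(prop-2-en-1-yl)benzene | C=CCc1c(OCOC)cc(C)c(Cl)c1OCOC | intermediate
19 | (2S,3S,4R)-3-{(3E)-5-[3-chloro-2,6-bis(methoxymethoxy)-4-methylphenyl]-3-methyl-2-oxopent-3-en-1-yl}-2,3,4-trimethylcyclohexan-1-one | COCOc1cc(C)c(Cl)c(OCOC)c1C/C=C(\C)C(=O)C[C@@]1(C)[C@H](C)CCC(=O)[C@H]1C | intermediate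
20 | catechol borate ester of 21 (2-alkoxy-1,3,2-benzodioxaborole bound through the new carbinol oxygen) | COCOc1cc(C)c(Cl)c(OCOC)c1C/C=C(\C)[C@@H](OB3Oc4ccccc4O3)C[C@@]1(C)[C@H](C)CCC(=O)[C@H]1C | intermediate
21 | (2S,3S,4R)-3-{(2S,3E)-5-[3-chloro-2,6-bis(methoxymethoxy)-4-methylphenyl]-2-hydroxy-3-methylpent-3-en-1-yl}-2,3,4-trimethylcyclohexan-1-one | COCOc1cc(C)c(Cl)c(OCOC)c1C/C=C(\C)[C@@H](O)C[C@@]1(C)[C@H](C)CCC(=O)[C@H]1C | intermediate
22 | (2S,3S,4R)-3-[(2S,3E)-5-(3-chloro-2,6-dihydroxy-4-methylphenyl)-2-hydroxy-3-methylpent-3-en-1-yl]-2,3,4-trimethylcyclohexan-1-one | Cc1cc(O)c(C/C=C(\C)[C@@H](O)C[C@@]2(C)[C@H](C)CCC(=O)[C@H]2C)c(O)c1Cl | intermediate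
23 | 2-chloro-5-hydroxy-3-methyl-6-{(2E,4S)-4-hydroxy-3-methyl-5-[(1S,2S,6R)-1,2,6-trimethyl-3-oxocyclohexyl]pent-2-en-1-yl}cyclohexa-2,5-diene-1,4-dione | CC1=C(Cl)C(=O)C(C/C=C(\C)[C@@H](O)C[C@@]2(C)[C@H](C)CCC(=O)[C@H]2C)=C(O)C1=O | target

**Step count and risks**

Total step count: 13. Longest linear sequence: 10 steps (steps 1–6 and 10–13); steps 7–9 make the arene partner.

The three steps most likely to fail:

Step 6 (key coupling). Alkenyl bromides are not an established partner for this aldehyde C–H acylation. The acyl radical can also add to the isopropenyl ketone product, and the amine and carbonate bases may trigger an intramolecular aldol of the keto aldehyde. The fallback sets out from 11. Pinnick oxidation (NaClO2, NaH2PO4, 2-methylbut-2-ene) gives 2-[(1S,2S,6R)-1,2,6-trimethyl-3-oxocyclohexyl]acetic acid F1. DCC and 2-mercaptopyridine convert this into S-(pyridin-2-yl) 2-[(1S,2S,6R)-1,2,6-trimethyl-3-oxocyclohexyl]ethanethioate F2. A reductive cross-electrophile acylation of F2 with 12 (NiCl2·dme, dtbbpy, Zn, DMA) then forms the same bond through a two-electron acyl nickel species, with no free acyl radical and no amine base, and comes back to the route at 13.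

Step 4 (conjugate addition/methylation). Proton transfer between enolate and product can give regioisomeric or double methylation, and the facial selectivity at C2 rests on a conformational argument. The fallback sets out from 8. The same vinyl addition is run with Me3SiCl present to isolate trimethyl{[(3S,4R)-3-ethenyl-3,4-dimethylcyclohex-1-en-1-yl]oxy}silane F3. Cyclopropanation of the enol ether (Et2Zn, CH2I2) on the face anti to the axial C3 methyl gives [(5-ethenyl-4,5-dimethylbicyclo[4.1.0]heptan-1-yl)oxy]trimethylsilane with the CH2 bridge cis to the ethenyl group F4. Ring opening with HCl in MeOH (Conia methylation) turns the bridge into the C2 methyl regiospecifically and comes back to the route at 10.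

Step 11 (CBS reduction). The ring ketone may compete, and the bulky CH2 substituent may lower or reverse facial discrimination. The fallback sets out from 19. Luche reduction (NaBH4, CeCl3·7H2O, MeOH, −78 °C) is selective for the conjugated ketone and gives 21 together with its epimer (2S,3S,4R)-3-{(2R,3E)-5-[3-chloro-2,6-bis(methoxymethoxy)-4-methylphenyl]-2-hydroxy-3-methylpent-3-en-1-yl}-2,3,4-trimethylcyclohexan-1-one F5. After chromatographic separation, F5 is inverted by Mitsunobu reaction (4-nitrobenzoic acid, PPh3, DIAD) to (2S,3E)-5-[3-chloro-2,6-bis(methoxymethoxy)-4-methylphenyl]-3-methyl-1-[(1S,2S,6R)-1,2,6-trimethyl-3-oxocyclohexyl]pent-3-en-2-yl 4-nitrobenzoate F6. Brief methanolysis (K2CO3, MeOH, 0 °C) comes back to the route at 21.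

Further compounds
F1 | step 6 | 2-[(1S,2S,6R)-1,2,6-trimethyl-3-oxocyclohexyl]acetic acid | OC(=O)C[C@@]1(C)[C@H](C)CCC(=O)[C@H]1C
F2 | step 6 | S-(pyridin-2-yl) 2-[(1S,2S,6R)-1,2,6-trimethyl-3-oxocyclohexyl]ethanethioate | O=C(Sc1ccccn1)C[C@@]1(C)[C@H](C)CCC(=O)[C@H]1C
F3 | step 4 | trimethyl{[(3S,4R)-3-ethenyl-3,4-dimethylcyclohex-1-en-1-yl]oxy}silane | C=C[C@@]1(C)[C@H](C)CCC(O[Si](C)(C)C)=C1
F4 | step 4 | [(5-ethenyl-4,5-dimethylbicyclo[4.1.0]heptan-1-yl)oxy]trimethylsilane, CH2 bridge cis to the ethenyl group | C=C[C@@]1(C)[C@H](C)CC[C@@]2(O[Si](C)(C)C)C[C@@H]12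
F5 | step 11 | (2S,3S,4R)-3-{(2R,3E)-5-[3-chloro-2,6-bis(methoxymethoxy)-4-methylphenyl]-2-hydroxy-3-methylpent-3-en-1-yl}-2,3,4-trimethylcyclohexan-1-one | COCOc1cc(C)c(Cl)c(OCOC)c1C/C=C(\C)[C@H](O)C[C@@]1(C)[C@H](C)CCC(=O)[C@H]1C
F6 | step 11 | (2S,3E)-5-[3-chloro-2,6-bis(methoxymethoxy)-4-methylphenyl]-3-methyl-1-[(1S,2S,6R)-1,2,6-trimethyl-3-oxocyclohexyl]pent-3-en-2-yl 4-nitrobenzoate | COCOc1cc(C)c(Cl)c(OCOC)c1C/C=C(\C)[C@@H](OC(=O)c1ccc(cc1)[N+](=O)[O-])C[C@@]1(C)[C@H](C)CCC(=O)[C@H]1C
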